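**Plan**

- Retrosynthesis: the two benzyl ethers and the two pyrimidine O-methyl groups come off last. The pyrrole is then opened at N7–C6 and the aroyl carbon is put back into the ring between N7 and C6, which turns the 6-aroylpyrrolo[2,3-d]pyrimidine into a 7-arylpyrido[2,3-d]pyrimidine 8-oxide.
- Enabling feature: the exocyclic ketone carbon on C6, directly beside the pyrrole nitrogen N7 and carrying the 4-oxyphenyl ring, is the former α-carbon (C7) of a 2-arylpyridine N-oxide ring fused to the pyrimidine.
- The pyridine ring is cut at C4a–C5 and C7–N8 into 4-amino-2,6-dimethoxypyrimidine and a chalcone. The chalcone is cut at its Cα=Cβ bond into O-benzylvanillin and 4-benzyloxyacetophenone.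
- Forward: chalcone, then the pyridine ring annulated onto the pyrimidine with dehydrogenation, then the N8-oxide, then light-driven contraction of the pyridine to the pyrrole, then hydrolysis to the uracil ring and hydrogenolysis.
- Stereochemistry: the target has no stereocentre; the racemic C5 centre of the dihydropyridine intermediate is erased on aromatisation.

Key step: step 4

Remark: the target is treated as the 1H,3H,7H-lactam tautomer. Atom numbers follow pyrido[2,3-d]pyrimidine (N1, C2, N3, C4, C4a, C5, C6, C7, N8, C8a) before the contraction and pyrrolo[2,3-d]pyrimidine (C5, C6, N7, C7a) after it.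

**Route**

Step 1
Reactants: 1 4-benzyloxy-3-methoxybenzaldehyde; 2 1-(4-benzyloxyphenyl)ethanone
Product: 3 (E)-3-(4-benzyloxy-3-methoxyphenyl)-1-(4-benzyloxyphenyl)prop-2-en-1-one
Conditions: NaOH (aq), EtOH, rt
Reagents that add atoms: none
Why: Claisen–Schmidt crossed aldol condensation; the aldehyde cannot enolise and the methyl ketone enolises on one side only, so a single enone forms, dehydration gives the conjugated E alkene, and the benzyl ethers are stable to hydroxide.

Step 2
Reactants: 3 (E)-3-(4-benzyloxy-3-methoxyphenyl)-1-(4-benzyloxyphenyl)prop-2-en-1-one; 4 4-amino-2,6-dimethoxypyrimidine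
Product: 6 5-(4-benzyloxy-3-methoxyphenyl)-7-(4-benzyloxyphenyl)-2,4-dimethoxypyrido[2,3-d]pyrimidine, via dihydropyridine 5 (not isolated)
Conditions: glacial AcOH, 110 °C; then DDQ (1.1 equiv), 1,4-dioxane, rt
Reagents that add atoms: none
Why: Hantzsch-type cyclocondensation well known for 6-aminopyrimidines and chalcones: the enamine-like C5 of 4 adds to the β-carbon of the acid-activated enone (Michael addition), the amino group condenses with the ketone to give 5 with the aldehyde-derived aryl at C5 and the ketone-derived aryl at C7, and DDQ dehydrogenates the 1,4-dihydropyridine to the pyridine.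

Step 3
Reactants: 6 5-(4-benzyloxy-3-methoxyphenyl)-7-(4-benzyloxyphenyl)-2,4-dimethoxypyrido[2,3-d]pyrimidine
Product: 7 5-(4-benzyloxy-3-methoxyphenyl)-7-(4-benzyloxyphenyl)-2,4-dimethoxypyrido[2,3-d]pyrimidine 8-oxide
Conditions: mCPBA (1.2 equiv), CH2Cl2, 0 °C to rt
Reagents that add atoms: mCPBA (3-chloroperoxybenzoic acid), O=C(OO)c1cccc(Cl)c1
Why: peracid N-oxidation of an azine; N8 should be the most nucleophilic ring nitrogen because N1 and N3 are inductively deactivated by the adjacent methoxy-bearing carbons (N3 by two, N1 additionally by two aza-substituted neighbours), as in the N-oxidation of 2-arylpyridines and 1,8-naphthyridines, and no other group present reacts with mCPBA.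

Step 4
Reactants: 7 5-(4-benzyloxy-3-methoxyphenyl)-7-(4-benzyloxyphenyl)-2,4-dimethoxypyrido[2,3-d]pyrimidine 8-oxide
Product: 9 6-(4-benzyloxybenzoyl)-5-(4-benzyloxy-3-methoxyphenyl)-2,4-dimethoxy-7H-pyrrolo[2,3-d]pyrimidine, via oxaziridine 8 (not isolated)
Conditions: hν (365 nm), Cu(OTf)2 (1 equiv), degassed MeCN (about 5 mM), rt
Reagents that add atoms: none
Why: Proposed new method: excitation of the N-oxide should close the oxygen onto C7 to give oxaziridine 8, whose N–O and C7–N8 bonds then break (directly or through the 1,2-oxazepine valence isomer) so that C7 becomes the aryl ketone carbon and N8 is left as a pyrimidinyl nitrene beside a (Z)-aroylvinyl group; the nitrogen adds to C6 and a hydrogen shift from C6 to nitrogen aromatises the pyrrole. The closest known reaction type is the photochemical contraction of monocyclic pyridine N-oxides to 2-acylpyrroles in the presence of divalent copper salts, and the final N–C6 bond formation parallels the cyclisation of ortho-vinyl aryl nitrenes to indoles. The one ring formed, the pyrrole, closes by a 6π 1,5-electrocyclisation of the nitrene (or its copper nitrenoid) onto alkene carbon C6, formally 5-endo; no stereocentre is created. Oxygen must go to C7 and not to the ring-fusion carbon C8a: an oxaziridine at C8a would destroy the pyrimidine sextet, whereas the one at C7 keeps it and is benzylic to the 4-benzyloxyphenyl ring, and C7 bears no hydrogen, so the lactam (2-pyridone) channel is closed. The N–C6 closure must also outrun an oxygen walk to C6 that would lead to a 1,3-oxazepine; Cu(OTf)2, which can chelate between the N-oxide oxygen and the peri nitrogen N1, is expected to hold the nitrogen-centred intermediate and steer it to C6. Degassed aprotic MeCN and 365 nm light, where the benzyl ethers do not absorb, should limit deoxygenation and solvolysis.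

Step 5
Reactants: 9 6-(4-benzyloxybenzoyl)-5-(4-benzyloxy-3-methoxyphenyl)-2,4-dimethoxy-7H-pyrrolo[2,3-d]pyrimidine
Product: 10 6-(4-benzyloxybenzoyl)-5-(4-benzyloxy-3-methoxyphenyl)-1H-pyrrolo[2,3-d]pyrimidine-2,4(3H,7H)-dione
Conditions: 3 M aq HCl, 1,4-dioxane, 90 °C
Reagents that add atoms: water, O
Why: acid-catalysed hydrolysis of the two imidate-type methoxy groups (water adds at C2 and C4 of the protonated pyrimidine and methanol leaves) is the standard unmasking of 2,4-dimethoxypyrimidines to uracils; the aryl methyl ether and the ketone are inert, and any benzyl ether lost here would only anticipate step 6.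

Step 6
Reactants: 10 6-(4-benzyloxybenzoyl)-5-(4-benzyloxy-3-methoxyphenyl)-1H-pyrrolo[2,3-d]pyrimidine-2,4(3H,7H)-dione
Product: 11 Rigidin C, 6-(4-hydroxybenzoyl)-5-(4-hydroxy-3-methoxyphenyl)-1H-pyrrolo[2,3-d]pyrimidine-2,4(3H,7H)-dione
Conditions: H2 (1 atm), 10% Pd/C, THF–MeOH, rt
Reagents that add atoms: none
Why: hydrogenolysis of aryl benzyl ethers over palladium on carbon is fast at 1 atm, whereas the ketone is a vinylogous amide of the pyrrole nitrogen with a para-oxygenated aryl group and should be too electron-rich to be reduced; the aryl methyl ether is untouched.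

**Compound list**

1 | 4-benzyloxy-3-methoxybenzaldehyde (O-benzylvanillin) | COc1cc(C=O)ccc1OCc1ccccc1 | starting material
2 | 1-(4-benzyloxyphenyl)ethanone | CC(=O)c1ccc(OCc2ccccc2)cc1 | starting material
3 | (E)-3-(4-benzyloxy-3-methoxyphenyl)-1-(4-benzyloxyphenyl)prop-2-en-1-one | O=C(/C=C/c1ccc(OCc2ccccc2)c(OC)c1)c1ccc(OCc2ccccc2)cc1 | intermediate
4 | 4-amino-2,6-dimethoxypyrimidine | COc1cc(N)nc(OC)n1 | starting material
5 | 5-(4-benzyloxy-3-methoxyphenyl)-7-(4-benzyloxyphenyl)-2,4-dimethoxy-5,8-dihydropyrido[2,3-d]pyrimidine, racemic, not isolated | COc1nc(OC)c2c(n1)NC(c1ccc(OCc3ccccc3)cc1)=CC2c1ccc(OCc2ccccc2)c(OC)c1 | intermediate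
6 | 5-(4-benzyloxy-3-methoxyphenyl)-7-(4-benzyloxyphenyl)-2,4-dimethoxypyrido[2,3-d]pyrimidine | COc1nc(OC)c2c(-c3ccc(OCc4ccccc4)c(OC)c3)cc(-c3ccc(OCc4ccccc4)cc3)nc2n1 | intermediate
7 | 5-(4-benzyloxy-3-methoxyphenyl)-7-(4-benzyloxyphenyl)-2,4-dimethoxypyrido[2,3-d]pyrimidine 8-oxide | COc1nc(OC)c2c(-c3ccc(OCc4ccccc4)c(OC)c3)cc(-c3ccc(OCc4ccccc4)cc3)[n+]([O-])c2n1 | intermediate
8 | oxaziridine valence isomer of 7 with oxygen bridging N8 and C7, racemic, presumed photochemical intermediate, not isolated | COc1nc(OC)c2c(n1)N1OC1(c1ccc(OCc3ccccc3)cc1)C=C2c1ccc(OCc2ccccc2)c(OC)c1 | intermediate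
9 | 6-(4-benzyloxybenzoyl)-5-(4-benzyloxy-3-methoxyphenyl)-2,4-dimethoxy-7H-pyrrolo[2,3-d]pyrimidine | COc1nc(OC)c2c(-c3ccc(OCc4ccccc4)c(OC)c3)c(C(=O)c3ccc(OCc4ccccc4)cc3)[nH]c2n1 | intermediate
10 | 6-(4-benzyloxybenzoyl)-5-(4-benzyloxy-3-methoxyphenyl)-1H-pyrrolo[2,3-d]pyrimidine-2,4(3H,7H)-dione | COc1cc(-c2c(C(=O)c3ccc(OCc4ccccc4)cc3)[nH]c3[nH]c(=O)[nH]c(=O)c23)ccc1OCc1ccccc1 | intermediate
11 | Rigidin C | COc1cc(-c2c(C(=O)c3ccc(O)cc3)[nH]c3[nH]c(=O)[nH]c(=O)c23)ccc1O | target

**Step count**

Total steps: 6. Longest linear sequence: 6 steps (from 1 or 2 to 11).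

**Steps most likely to fail**

Step 4 (proposed method). The excited N-oxide may simply lose oxygen back to the pyridine. Alternatively the oxygen may walk from C7 to C6 and lead through a 1,3-oxazepine to N-acyl products, so that N–C6 closure with the acyl group kept on carbon is outcompeted. Prolonged irradiation may also degrade the aroylpyrrole.

Fallback by known chemistry, building the pyrrole by condensation instead of ring contraction. It sets out from 2 (with 1) and rejoins the route at 10.
- α-Bromination of 2 with CuBr2 in EtOAc–CHCl3 at reflux should give 2-bromo-1-(4-benzyloxyphenyl)ethanone F1.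
- Displacement with methanesulfonamide and K2CO3 in MeCN should give N-[2-(4-benzyloxyphenyl)-2-oxoethyl]methanesulfonamide F2.
- Three-component condensation of F2 with aldehyde 1 and 2-cyanoacetamide (catalytic K2CO3, EtOH, reflux) proceeds by Knoevenagel condensation, Michael addition, cyclisation onto the nitrile and loss of methanesulfinate. It should give 2-amino-5-(4-benzyloxybenzoyl)-4-(4-benzyloxy-3-methoxyphenyl)-1H-pyrrole-3-carboxamide F3.
- Heating F3 with oxalyl chloride in diglyme closes the pyrimidinedione through the acyl isocyanate and delivers 10, which continues with step 6.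

Step 3. Oxygen transfer may occur at N1 instead of, or in addition to, N8, or N8 may react sluggishly because of the flanking aryl group, so that an isomeric or doubly oxidised N-oxide is formed that cannot contract to the pyrrole.

Fallback: the order of unmasking and oxidation is exchanged so that only one ring nitrogen can be oxidised. It sets out from 6 and rejoins the route at 10.
- Hydrolysis of 6 with 3 M aq HCl in 1,4-dioxane at 90 °C should give 5-(4-benzyloxy-3-methoxyphenyl)-7-(4-benzyloxyphenyl)pyrido[2,3-d]pyrimidine-2,4(1H,3H)-dione F4, in which N1 and N3 are lactam nitrogens.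
- mCPBA in CH2Cl2–DMF then can only oxidise N8, giving 5-(4-benzyloxy-3-methoxyphenyl)-7-(4-benzyloxyphenyl)pyrido[2,3-d]pyrimidine-2,4(1H,3H)-dione 8-oxide F5, whose N-oxide oxygen is hydrogen-bonded to N1–H.
- Irradiation of F5 under the conditions of step 4 contracts the ring at the dione stage and gives 10 directly; this is the same untested contraction applied to a different substrate.

Step 2. The conjugate addition of the pyrimidine C5 to an enone deactivated by two para-alkoxy donors may stall, and acetolysis of a pyrimidine methoxy group may compete at the temperature then required.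

Fallback: a Bohlmann–Rahtz-type heteroannulation with the more electrophilic ynone, which needs no dehydrogenation. It sets out from 1 and rejoins the route at 6.
- Homologation of 1 with dimethyl (1-diazo-2-oxopropyl)phosphonate and K2CO3 in MeOH should give 1-benzyloxy-4-ethynyl-2-methoxybenzene F6.
- Acyl Sonogashira coupling of F6 with 4-benzyloxybenzoyl chloride (PdCl2(PPh3)2, CuI, Et3N, THF, rt) should give 3-(4-benzyloxy-3-methoxyphenyl)-1-(4-benzyloxyphenyl)prop-2-yn-1-one F7.
- Heating F7 with 4 and catalytic ZnBr2 in toluene should give 6 by Michael addition of C5 to the alkyne carbon bearing the guaiacyl ring and cyclodehydration of the amino group onto the ketone.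

**Further compounds**

F1 | step 4 | 2-bromo-1-(4-benzyloxyphenyl)ethanone | O=C(CBr)c1ccc(OCc2ccccc2)cc1
F2 | step 4 | N-[2-(4-benzyloxyphenyl)-2-oxoethyl]methanesulfonamide | CS(=O)(=O)NCC(=O)c1ccc(OCc2ccccc2)cc1
F3 | step 4 | 2-amino-5-(4-benzyloxybenzoyl)-4-(4-benzyloxy-3-methoxyphenyl)-1H-pyrrole-3-carboxamide | COc1cc(-c2c(C(=O)c3ccc(OCc4ccccc4)cc3)[nH]c(N)c2C(N)=O)ccc1OCc1ccccc1
F4 | step 3 | 5-(4-benzyloxy-3-methoxyphenyl)-7-(4-benzyloxyphenyl)pyrido[2,3-d]pyrimidine-2,4(1H,3H)-dione | COc1cc(-c2cc(-c3ccc(OCc4ccccc4)cc3)nc3[nH]c(=O)[nH]c(=O)c23)ccc1OCc1ccccc1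
F5 | step 3 | 5-(4-benzyloxy-3-methoxyphenyl)-7-(4-benzyloxyphenyl)pyrido[2,3-d]pyrimidine-2,4(1H,3H)-dione 8-oxide | COc1cc(-c2cc(-c3ccc(OCc4ccccc4)cc3)[n+]([O-])c3[nH]c(=O)[nH]c(=O)c23)ccc1OCc1ccccc1
F6 | step 2 | 1-benzyloxy-4-ethynyl-2-methoxybenzene | C#Cc1ccc(OCc2ccccc2)c(OC)c1
F7 | step 2 | 3-(4-benzyloxy-3-methoxyphenyl)-1-(4-benzyloxyphenyl)prop-2-yn-1-one | COc1cc(C#CC(=O)c2ccc(OCc3ccccc3)cc2)ccc1OCc1ccccc1
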